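The ring-closing bond is the aryl–CH2 bond joining ring A (the 4-oxygenated ring of the biaryl) to the two-carbon bridge that leads to ring B. Without that bond, ring A is a para-substituted phenyl ring whose two C–H bonds ortho to the biaryl axis are equivalent, and the phenol oxygen of ring D sits ortho to the same axis. A hydroxyl-directed, palladium-catalysed C–H olefination therefore closes the 16-membered ring onto a vinyl group on ring B with no prior functionalisation of ring A. The precursor is an open-chain four-ring styrene with benzyl ethers on rings A and B; a single hydrogenation then saturates the new alkene and frees both phenols.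

Key step: step 6

Ring labels: ring A = 4-oxygenated biaryl ring; ring D = the other biaryl ring (OH ortho to the axis); ring C = para-phenylene; ring B = the catechol-derived ring.

Assumption: the target has no stereocentre and is treated as the achiral constitution shown; the macrocyclic stilbene 11 is drawn E (usual outcome of syn-β-hydride elimination), and a Z isomer would serve equally because step 7 removes the double bond.

Step 1
Reactants: 1 2-bromo-3-hydroxybenzaldehyde; 2 [4-(benzyloxy)phenyl]boronic acid
Product: 3 4'-(benzyloxy)-6-hydroxybiphenyl-2-carbaldehyde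
Conditions: Pd(OAc)2 (3 mol %), SPhos (6 mol %), K3PO4, toluene/H2O, 90 °C
Reagents that add atoms: none
Why: Suzuki–Miyaura coupling, in which the bulky biarylphosphine should cope with the di-ortho-substituted bromide while the free phenol and the aldehyde tolerate aqueous phosphate.

Step 2
Reactants: 3 4'-(benzyloxy)-6-hydroxybiphenyl-2-carbaldehyde
Product: 4 4'-(benzyloxy)-6-vinylbiphenyl-2-ol
Conditions: MePPh3Br (2.5 equiv), KOtBu (2.4 equiv), THF, 0 °C to rt
Reagents that add atoms: methyltriphenylphosphonium bromide, C[P+](c1ccccc1)(c1ccccc1)c1ccccc1.[Br-]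
Why: Wittig methylenation, with one extra equivalent of ylide covering the phenol, whose phenoxide is meta to the aldehyde and should not deactivate it.

Step 3
Reactants: 5 4-(benzyloxy)-3-hydroxybenzaldehyde; 6 (4-bromophenyl)boronic acid
Product: 7 4-(benzyloxy)-3-(4-bromophenoxy)benzaldehyde
Conditions: Cu(OAc)2 (20 mol %), pyridine, 4 Å MS, CH2Cl2, O2 (1 atm), rt
Reagents that add atoms: none
Why: Chan–Lam O-arylation at room temperature should leave the aryl bromide and the aldehyde untouched, so ring C arrives with the halide needed in step 4.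

Step 4
Reactants: 4 4'-(benzyloxy)-6-vinylbiphenyl-2-ol; 7 4-(benzyloxy)-3-(4-bromophenoxy)benzaldehyde
Product: 9 4-(benzyloxy)-3-{4-[2-(4'-(benzyloxy)-6-hydroxybiphenyl-2-yl)ethyl]phenoxy}benzaldehyde, via alkylborane borinate 8 (not isolated)
Conditions: 9-BBN (2.2 equiv), THF, 0 to 50 °C; then aq. K3PO4, 7, Pd(dppf)Cl2 (5 mol %), THF/DMF, 60 °C
Reagents that add atoms: none
Why: Anti-Markovnikov hydroboration of the styrene followed by B-alkyl Suzuki–Miyaura coupling; one equivalent of borane is taken up by the phenol as a borinate that the aqueous base cleaves, and the same base destroys residual B–H before the aldehyde-bearing bromide is added.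

Step 5
Reactants: 9 4-(benzyloxy)-3-{4-[2-(4'-(benzyloxy)-6-hydroxybiphenyl-2-yl)ethyl]phenoxy}benzaldehyde
Product: 10 4'-(benzyloxy)-6-(2-{4-[2-(benzyloxy)-5-vinylphenoxy]phenyl}ethyl)biphenyl-2-ol
Conditions: MePPh3Br (2.5 equiv), KOtBu (2.4 equiv), THF, 0 °C to rt
Reagents that add atoms: methyltriphenylphosphonium bromide, C[P+](c1ccccc1)(c1ccccc1)c1ccccc1.[Br-]
Why: Wittig methylenation of the only carbonyl group, with excess ylide absorbing the ring D phenol proton.

Step 6
Reactants: 10 4'-(benzyloxy)-6-(2-{4-[2-(benzyloxy)-5-vinylphenoxy]phenyl}ethyl)biphenyl-2-ol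
Product: 11 di-O-benzyl dehydro derivative of the target (16-membered macrocyclic E-stilbene; CH=CH between rings A and B, ring D phenol free)
Conditions: Pd(OAc)2 (10 mol %), Cu(OAc)2 (20 mol %), 4 Å MS, DMF, air, 100 °C, slow addition (2 mM)
Reagents that add atoms: none
Why: The ring D phenoxide binds Pd(OAc)2, and concerted metalation–deprotonation at one of the two homotopic ortho C–H bonds of ring A gives a six-membered oxapalladacycle; the ring B styrene then inserts with the aryl group going to the terminal carbon, and syn-β-hydride elimination releases the stilbene while the zerovalent palladium is reoxidised by Cu(OAc)2 and O2. The closest known reaction type is the hydroxyl-directed Fujiwara–Moritani (oxidative Heck) olefination of 2-arylphenols with styrenes and acrylates, together with palladium-catalysed C–H olefination macrocyclisations of tethered alkenes. The 16-membered ring closes in a 16-endo-trig mode, with both alkene carbons inside the ring. No stereocentre is formed, and the alkene geometry is irrelevant because step 7 saturates it. The step needs site selectivity (the ring D hydroxyl reaches only the two equivalent ortho positions of ring A, and all other phenols are benzylated), terminal regioselectivity of insertion (styrenes place palladium at the benzylic carbon) and ring closure over oligomerisation (slow addition at high dilution).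

Step 7
Reactants: 11 di-O-benzyl dehydro derivative of the target
Product: 12 target
Conditions: H2 (1 atm), Pd/C, EtOAc/MeOH, rt
Reagents that add atoms: none
Why: Heterogeneous hydrogenation should saturate the stilbene and hydrogenolyse both aryl benzyl ethers in one operation, the diaryl ether and biaryl being inert.

Compound list
1 | 2-bromo-3-hydroxybenzaldehyde | O=Cc1cccc(O)c1Br | starting material
2 | [4-(benzyloxy)phenyl]boronic acid | OB(O)c1ccc(OCc2ccccc2)cc1 | starting material
3 | 4'-(benzyloxy)-6-hydroxybiphenyl-2-carbaldehyde | O=Cc1cccc(O)c1-c1ccc(OCc2ccccc2)cc1 | intermediate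
4 | 4'-(benzyloxy)-6-vinylbiphenyl-2-ol | C=Cc1cccc(O)c1-c1ccc(OCc2ccccc2)cc1 | intermediate
5 | 4-(benzyloxy)-3-hydroxybenzaldehyde | O=Cc1ccc(OCc2ccccc2)c(O)c1 | starting material
6 | (4-bromophenyl)boronic acid | OB(O)c1ccc(Br)cc1 | starting material
7 | 4-(benzyloxy)-3-(4-bromophenoxy)benzaldehyde | O=Cc1ccc(OCc2ccccc2)c(Oc2ccc(Br)cc2)c1 | intermediate
8 | alkylborane borinate: 9-{2-[4'-(benzyloxy)-6-(9-borabicyclo[3.3.1]nonan-9-yloxy)biphenyl-2-yl]ethyl}-9-borabicyclo[3.3.1]nonane | C(Oc1ccc(cc1)-c1c(OB2C3CCCC2CCC3)cccc1CCB1C2CCCC1CCC2)c1ccccc1 | intermediate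
9 | 4-(benzyloxy)-3-{4-[2-(4'-(benzyloxy)-6-hydroxybiphenyl-2-yl)ethyl]phenoxy}benzaldehyde | O=Cc1ccc(OCc2ccccc2)c(c1)Oc1ccc(cc1)CCc1cccc(O)c1-c1ccc(OCc2ccccc2)cc1 | intermediate
10 | 4'-(benzyloxy)-6-(2-{4-[2-(benzyloxy)-5-vinylphenoxy]phenyl}ethyl)biphenyl-2-ol | C=Cc1ccc(OCc2ccccc2)c(c1)Oc1ccc(cc1)CCc1cccc(O)c1-c1ccc(OCc2ccccc2)cc1 | intermediate
11 | di-O-benzyl dehydro derivative of the target (macrocyclic E-stilbene) | O(Cc1ccccc1)c1ccc2c(c1)/C=C/c1ccc(OCc3ccccc3)c(c1)Oc1ccc(cc1)CCc1cccc(O)c1-2 | intermediate
12 | target | Oc1ccc2c(c1)CCc1ccc(O)c(c1)Oc1ccc(cc1)CCc1cccc(O)c1-2 | target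

Total step count: 7. Longest linear sequence: 6 steps (1, 2, 4, 5, 6, 7 from compound 1).

Steps most likely to fail

Step 6. Cyclopalladation may be slow on the twisted, tri-ortho-substituted biaryl. Intermolecular olefination (oligomerisation), or oxidative O-cyclisation of the ring D phenol onto the new stilbene, may outrun or follow ring closure. Strain in the unsaturated 16-membered ring may also raise the barrier. Fallback: the same bond is closed at the saturated level from a pre-halogenated ring A. Setting out from 1, Suzuki–Miyaura coupling with (2-chloro-4-methoxyphenyl)boronic acid (Pd(PPh3)4, Na2CO3, DME/H2O; the C–Br bond reacts, the C–Cl bond stays) would give 2'-chloro-6-hydroxy-4'-methoxybiphenyl-2-carbaldehyde F1. Wittig methylenation would give 2'-chloro-4'-methoxy-6-vinylbiphenyl-2-ol F2. Hydroboration with 9-BBN would give the alkylborane borinate F3, which would be coupled in the same flask with 7 (Pd(dppf)Cl2, aq. K3PO4; aryl chloride untouched) to the chloro seco-aldehyde F4. A second methylenation would give the chloro seco-styrene F5. Hydroboration of the ring B vinyl group would give the alkylborane borinate F6, and intramolecular B-alkyl Suzuki–Miyaura coupling at the ring A chloride (Pd(OAc)2, SPhos, K3PO4, THF/H2O, high dilution) would give the saturated macrocycle F7. BBr3 (CH2Cl2, −78 °C to rt) would cleave the methyl and benzyl ethers and return to the route at 12.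

Step 4. Hydroboration of the hindered styrene may be incomplete in the presence of the free phenol, and the alkylborane may suffer protodeboronation or β-hydride elimination during coupling. Surviving B–H may also reduce the aldehyde. Fallback: from 4 and 7, Mizoroki–Heck coupling (Pd(OAc)2, P(o-tol)3, K2CO3, DMF, 100 °C) would give the E-stilbene aldehyde F8. Diimide reduction (dipotassium azodicarboxylate, AcOH, MeOH/THF), which touches neither the aldehyde nor the benzyl ethers, would then return to the route at 9.

Step 3. Transmetalation and C–O bond formation may be slow with the electron-poor, ortho-alkoxylated phenol, so protodeboronation and homocoupling of the boronic acid consume the partner. Fallback: from 5, Ullmann-type coupling with 1-bromo-4-iodobenzene (CuI, N,N-dimethylglycine, Cs2CO3, dioxane, 90 °C), selective for the C–I bond, would return directly at 7 without any new compound.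

Further compounds
F1 | step 6 | 2'-chloro-6-hydroxy-4'-methoxybiphenyl-2-carbaldehyde | O=Cc1cccc(O)c1-c1ccc(OC)cc1Cl
F2 | step 6 | 2'-chloro-4'-methoxy-6-vinylbiphenyl-2-ol | C=Cc1cccc(O)c1-c1ccc(OC)cc1Cl
F3 | step 6 | alkylborane borinate from F2 | COc1ccc(c(Cl)c1)-c1c(OB2C3CCCC2CCC3)cccc1CCB1C2CCCC1CCC2
F4 | step 6 | 4-(benzyloxy)-3-{4-[2-(2'-chloro-6-hydroxy-4'-methoxybiphenyl-2-yl)ethyl]phenoxy}benzaldehyde | O=Cc1ccc(OCc2ccccc2)c(c1)Oc1ccc(cc1)CCc1cccc(O)c1-c1ccc(OC)cc1Cl
F5 | step 6 | 2'-chloro-4'-methoxy-6-(2-{4-[2-(benzyloxy)-5-vinylphenoxy]phenyl}ethyl)biphenyl-2-ol | C=Cc1ccc(OCc2ccccc2)c(c1)Oc1ccc(cc1)CCc1cccc(O)c1-c1ccc(OC)cc1Cl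
F6 | step 6 | alkylborane borinate from F5 | COc1ccc(c(Cl)c1)-c1c(OB2C3CCCC2CCC3)cccc1CCc1ccc(cc1)Oc1cc(CCB2C3CCCC2CCC3)ccc1OCc1ccccc1
F7 | step 6 | ring A O-methyl, ring B O-benzyl derivative of the target | COc1ccc2c(c1)CCc1ccc(OCc3ccccc3)c(c1)Oc1ccc(cc1)CCc1cccc(O)c1-2
F8 | step 4 | 4-(benzyloxy)-3-{4-[(E)-2-(4'-(benzyloxy)-6-hydroxybiphenyl-2-yl)vinyl]phenoxy}benzaldehyde | O=Cc1ccc(OCc2ccccc2)c(c1)Oc1ccc(cc1)/C=C/c1cccc(O)c1-c1ccc(OCc2ccccc2)cc1
F0 | step 3 | none | none
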